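## Retrosynthetic overview

- The enone C(=O)–Cα bond is cut first: Rh-catalysed, phenol-chelated aldehyde C–H activation (hydroacylation) joins a dihydrobenzofuran salicylaldehyde to 4-ethynylphenol.
- The dihydrofuran ring is the only ring made (both benzene rings are bought). It comes from a formal (3+2) annulation of 2,4-dihydroxybenzaldehyde with (S)-3,3-dimethyloxirane-2-carbaldehyde: aryl C–C bond first, then 5-exo O–C2 closure.
- The epoxy aldehyde comes from prenol (asymmetric epoxidation, oxidation), the benzaldehyde from resorcinol (formylation), the alkyne from 4-iodophenol and TMS-acetylene (Sonogashira, desilylation).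
- Three branches, no protecting groups.

Assumption: the target is taken exactly as drawn, (2S,3S), which places the 3-OH trans to the 2-(2-hydroxypropan-2-yl) group; ethynyltrimethylsilane is counted as a starting material, DMF and t-BuOOH as reagents.

## Route

Step 1
Reactants: 1 resorcinol
Product: 3 2,4-dihydroxybenzaldehyde, via iminium chloride 2 (not isolated)
Conditions: POCl3, DMF, MeCN, −15 °C → rt; then H2O, 50 °C
Reagents that add atoms: N,N-dimethylformamide, CN(C)C=O; water, O
Why: Vilsmeier–Haack formylation, in which the chloroiminium ion attacks resorcinol at C4 (para to one OH, ortho to the other, the least hindered doubly activated site) and the iminium salt is hydrolysed to the aldehyde, with no stereocentre formed.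

Step 2
Reactants: 4 3-methylbut-2-en-1-ol
Product: 5 [(2R)-3,3-dimethyloxiran-2-yl]methanol
Conditions: Ti(OiPr)4 (10 mol%), D-(−)-DIPT (12 mol%), t-BuOOH (anhydrous), 4 Å MS, CH2Cl2, −20 °C; non-aqueous work-up
Reagents that add atoms: tert-butyl hydroperoxide, CC(C)(C)OO
Why: Sharpless asymmetric epoxidation, in which the Ti–tartrate–allyl alkoxide complex delivers the peroxide oxygen to one alkene face; D-(−)-tartrate is the mirror image of the L-(+)-series that gives 2S epoxy alcohols and therefore sets C2 as R.

Step 3
Reactants: 5 [(2R)-3,3-dimethyloxiran-2-yl]methanol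
Product: 6 (2S)-3,3-dimethyloxirane-2-carbaldehyde
Conditions: TEMPO (10 mol%), PhI(OAc)2 (1.1 equiv), CH2Cl2, 0 °C → rt; NaHCO3 wash, used as a titrated solution
Reagents that add atoms: none
Why: TEMPO/oxoammonium oxidation of the primary alcohol stops at the aldehyde under anhydrous conditions and leaves the epoxide and its non-enolisable stereocentre untouched (the descriptor changes from R to S only through the CIP priority change).

Step 4
Reactants: 3 2,4-dihydroxybenzaldehyde; 6 (2S)-3,3-dimethyloxirane-2-carbaldehyde
Product: 8 (2S,3S)-3,4-dihydroxy-2-(2-hydroxypropan-2-yl)-2,3-dihydro-1-benzofuran-5-carbaldehyde, via threo epoxy alcohol 7 (not isolated)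
Conditions: Mg(OMe)2 (1.1 equiv), toluene–CH2Cl2 (MeOH stripped), then 6, −20 °C → rt; then K2CO3 (0.2 equiv), MeOH, 50 °C; aq. NH4Cl
Reagents that add atoms: none
Why: Proposed new method: a magnesium-templated formal (3+2) annulation of a resorcinol-type phenol with an α,β-epoxy aldehyde, in which the Mg bis-phenoxide of 3 attacks through C3 (ortho to both O–Mg groups) the Mg-bound aldehyde of 6 in a closed six-membered transition state whose Mg also chelates the epoxide oxygen, so that the aryl carbon is delivered anti to the CMe2 carbon (Cram-chelate sense) to give the threo S-carbinol 7, after which the non-chelated 4-phenoxide opens the epoxide 5-exo at the secondary carbon with inversion (R → S) to give the trans 2S,3S ring; the closest known reactions are the ortho-specific hydroxyalkylation of magnesium phenoxides by aldehydes (the first stage of Mg-mediated ortho-formylation), the C3-selective base-mediated chromene annulation of 3 with enals, and the base-induced 5-exo cyclisation of o-(2,3-epoxyalkyl)phenols.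

Step 5
Reactants: 9 4-iodophenol; 10 ethynyltrimethylsilane
Product: 11 4-[(trimethylsilyl)ethynyl]phenol
Conditions: Pd(PPh3)2Cl2 (2 mol%), CuI (4 mol%), Et3N, THF, rt
Reagents that add atoms: none
Why: Sonogashira coupling (oxidative addition of Pd(0) into the aryl C–I bond, copper-acetylide transmetallation, reductive elimination), which tolerates the free phenol at room temperature.

Step 6
Reactants: 11 4-[(trimethylsilyl)ethynyl]phenol
Product: 12 4-ethynylphenol
Conditions: K2CO3 (0.2 equiv), MeOH, rt; used at once
Reagents that add atoms: none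
Why: Methoxide-catalysed protodesilylation of the alkynyl C–Si bond through a pentacoordinate silicate releases the terminal alkyne, which is carried forward immediately because it polymerises on storage.

Step 7
Reactants: 8 (2S,3S)-3,4-dihydroxy-2-(2-hydroxypropan-2-yl)-2,3-dihydro-1-benzofuran-5-carbaldehyde; 12 4-ethynylphenol
Product: 13 brosimacutin G, (E)-1-[(2S,3S)-3,4-dihydroxy-2-(2-hydroxypropan-2-yl)-2,3-dihydro-1-benzofuran-5-yl]-3-(4-hydroxyphenyl)prop-2-en-1-one
Conditions: [Rh(cod)Cl]2 (2.5 mol%), dppf (5 mol%), Na2CO3 (10 mol%), 12 (1.5 equiv), toluene–THF, 80 °C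
Reagents that add atoms: none
Why: Rh(I)-catalysed chelation-assisted alkyne hydroacylation (aldehyde C–H activation), in which the rhodium phenoxide of the salicylaldehyde unit inserts into the formyl C–H bond to give a five-membered acyl-rhodium hydride that resists decarbonylation, syn hydrometallation of 12 puts Rh on the terminal carbon, and C–C reductive elimination gives the linear E-enone without touching C2 or C3.

## Compound list

1 | resorcinol (benzene-1,3-diol) | Oc1cccc(O)c1 | starting material
2 | [(2,4-dihydroxyphenyl)methylidene]dimethylammonium chloride | C[N+](C)=Cc1ccc(O)cc1O.[Cl-] | intermediate (not isolated)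
3 | 2,4-dihydroxybenzaldehyde | O=Cc1ccc(O)cc1O | intermediate
4 | 3-methylbut-2-en-1-ol (prenol) | CC(C)=CCO | starting material
5 | [(2R)-3,3-dimethyloxiran-2-yl]methanol | OC[C@H]1OC1(C)C | intermediate
6 | (2S)-3,3-dimethyloxirane-2-carbaldehyde | O=C[C@H]1OC1(C)C | intermediate
7 | 3-[(S)-[(2R)-3,3-dimethyloxiran-2-yl](hydroxy)methyl]-2,4-dihydroxybenzaldehyde (threo; present as its Mg salt) | O=Cc1ccc(O)c([C@H](O)[C@H]2OC2(C)C)c1O | intermediate (not isolated)
8 | (2S,3S)-3,4-dihydroxy-2-(2-hydroxypropan-2-yl)-2,3-dihydro-1-benzofuran-5-carbaldehyde (3-OH trans to the C2 side chain) | CC(C)(O)[C@H]1Oc2ccc(C=O)c(O)c2[C@@H]1O | intermediate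
9 | 4-iodophenol | Oc1ccc(I)cc1 | starting material
10 | ethynyltrimethylsilane | C#C[Si](C)(C)C | starting material
11 | 4-[(trimethylsilyl)ethynyl]phenol | C[Si](C)(C)C#Cc1ccc(O)cc1 | intermediate
12 | 4-ethynylphenol | C#Cc1ccc(O)cc1 | intermediate
13 | brosimacutin G, (E)-1-[(2S,3S)-3,4-dihydroxy-2-(2-hydroxypropan-2-yl)-2,3-dihydro-1-benzofuran-5-yl]-3-(4-hydroxyphenyl)prop-2-en-1-one | CC(C)(O)[C@H]1Oc2ccc(C(=O)/C=C/c3ccc(O)cc3)c(O)c2[C@@H]1O | target

## Step count and risks

Total step count: 7. Longest linear sequence: 4 steps (4 → 5 → 6 → 8 → 13), which is 4/7 of the total.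

**Step 4 (the proposed new annulation).** It can fail in several ways:
- attack at C5 instead of C3;
- non-chelated (Felkin) addition, which would give the erythro adduct and hence the cis (2S,3R) diastereomer;
- 6-endo opening to a chromandiol;
- Oppenauer-type oxidation of the new benzylic Mg alkoxide by excess 6.

The fallback uses known chemistry, sets out from 1 and comes back at 8.
- Resorcinol 1 is benzylated (BnBr, K2CO3, DMF) to 1,3-bis(benzyloxy)benzene F1.
- Directed ortho-lithiation between the two ethers (n-BuLi, THF, 0 °C) gives [2,6-bis(benzyloxy)phenyl]lithium F2.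
- F2 is added with MgBr2·OEt2 at −78 °C to aldehyde 6, and the threo adduct (S)-[2,6-bis(benzyloxy)phenyl][(2R)-3,3-dimethyloxiran-2-yl]methanol F3 is separated from its carbinol epimer by chromatography.
- Hydrogenolysis (H2, Pd/C, EtOAc, Et3N) gives 2-[(S)-[(2R)-3,3-dimethyloxiran-2-yl](hydroxy)methyl]benzene-1,3-diol F4.
- K2CO3 in MeOH closes F4 5-exo with inversion to (2S,3S)-2-(2-hydroxypropan-2-yl)-2,3-dihydro-1-benzofuran-3,4-diol F5.
- Mg-mediated ortho-formylation (MgCl2, Et3N, paraformaldehyde, MeCN, 60 °C) at the only free position ortho to the phenol gives 8.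

**Step 7 (hydroacylation).** The risks are branched (α-aryl enone) instead of linear insertion with an aryl alkyne, alkyne oligomerisation, oxa-Michael closure of the 2'-hydroxychalcone to a flavanone, and loss of the benzylic 3-OH on heating. The fallback replaces the C–H activation by a Claisen–Schmidt condensation; it sets out from 1 and 9, uses 6, and comes back at 13.
- Resorcinol 1 is C-acetylated (AcOH, ZnCl2, 140 °C) to 1-(2,4-dihydroxyphenyl)ethan-1-one F6.
- F6 undergoes the step 4 annulation with 6 through 1-{3-[(S)-[(2R)-3,3-dimethyloxiran-2-yl](hydroxy)methyl]-2,4-dihydroxyphenyl}ethan-1-one F7 (not isolated) to 1-[(2S,3S)-3,4-dihydroxy-2-(2-hydroxypropan-2-yl)-2,3-dihydro-1-benzofuran-5-yl]ethan-1-one F8.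
- 4-Iodophenol 9 is converted by Pd-catalysed reductive carbonylation (CO, HCO2Na, Pd(PPh3)2Cl2, DMF, 100 °C) into 4-hydroxybenzaldehyde F9.
- Condensation of F8 with F9 (aq. KOH, EtOH, rt) gives 13.

**Step 3 (making and handling 6).** The aldehyde is volatile, water-soluble and hydrate-prone, and the acetic acid by-product can open the epoxide. The fallback reverses the order of oxidation and epoxidation; it sets out from 4 and comes back at 6, bypassing 5.
- Prenol 4 is oxidised with MnO2 (CH2Cl2, rt) to 3-methylbut-2-enal F10.
- F10 is epoxidised under iminium organocatalysis (aq. H2O2, CH2Cl2, rt) with the (S)-diarylprolinol trimethylsilyl ether, the catalyst enantiomer that gives (S)-6. The resulting solution of 6 is used directly in step 4; the ee is expected to be lower than from step 2 and may need upgrading by recrystallising 8.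

## Further compounds

F1 | step 4 | 1,3-bis(benzyloxy)benzene | c1ccc(COc2cccc(OCc3ccccc3)c2)cc1
F2 | step 4 | [2,6-bis(benzyloxy)phenyl]lithium | [Li]c1c(OCc2ccccc2)cccc1OCc1ccccc1
F3 | step 4 | (S)-[2,6-bis(benzyloxy)phenyl][(2R)-3,3-dimethyloxiran-2-yl]methanol | O[C@@H](c1c(OCc2ccccc2)cccc1OCc1ccccc1)[C@H]1OC1(C)C
F4 | step 4 | 2-[(S)-[(2R)-3,3-dimethyloxiran-2-yl](hydroxy)methyl]benzene-1,3-diol | O[C@@H](c1c(O)cccc1O)[C@H]1OC1(C)C
F5 | step 4 | (2S,3S)-2-(2-hydroxypropan-2-yl)-2,3-dihydro-1-benzofuran-3,4-diol | CC(C)(O)[C@H]1Oc2cccc(O)c2[C@@H]1O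
F6 | step 7 | 1-(2,4-dihydroxyphenyl)ethan-1-one | CC(=O)c1ccc(O)cc1O
F7 | step 7 | 1-{3-[(S)-[(2R)-3,3-dimethyloxiran-2-yl](hydroxy)methyl]-2,4-dihydroxyphenyl}ethan-1-one | CC(=O)c1ccc(O)c([C@H](O)[C@H]2OC2(C)C)c1O
F8 | step 7 | 1-[(2S,3S)-3,4-dihydroxy-2-(2-hydroxypropan-2-yl)-2,3-dihydro-1-benzofuran-5-yl]ethan-1-one | CC(C)(O)[C@H]1Oc2ccc(C(C)=O)c(O)c2[C@@H]1O
F9 | step 7 | 4-hydroxybenzaldehyde | O=Cc1ccc(O)cc1
F10 | step 3 | 3-methylbut-2-enal | CC(C)=CC=O
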